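**Retrosynthetic overview**
1. Target 11 ⇒ diacid lactone 9: the C4 methylidene goes on last (carboxylation, then decarboxylative methylenation). 9 ⇒ diester lactone 8 by ester hydrolysis.
2. Key disconnection 8 ⇒ 7: the lactone O1–C2 bond. The only ring is closed here by a carboxylate-directed, stereoselective γ-C(sp3)–H lactonisation of an open-chain succinic half-ester, which sets C2.
3. 7 ⇒ 6: asymmetric hydrogenation of a Stobbe half-ester, which sets C3.
4. 6 ⇒ aldehyde 3 + dimethyl succinate 4 (Stobbe condensation). 3 ⇒ hexadecanolide 1 by methanolysis and oxidation.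

Assumption: the side chain is read as (CH2)14CO2H and the target as (2R,3S) with the 2-alkyl and 3-carboxyl groups trans (oxolane numbering: O1, C2 alkyl, C3 CO2H, C4 methylidene, C5 C=O).

**Step 1**
Reactants: 1 hexadecanolide (oxacycloheptadecan-2-one)
Product: 2 methyl 16-hydroxyhexadecanoate
Conditions: H2SO4 (cat.), MeOH, reflux
Reagents that add atoms: methanol, CO
Why: Acid-catalysed ring-opening transesterification of the macrolactone is driven to completion by the large excess of methanol and creates no stereocentre.

**Step 2**
Reactants: 2 methyl 16-hydroxyhexadecanoate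
Product: 3 methyl 16-oxohexadecanoate
Conditions: TEMPO (1 mol%), KBr (0.1 equiv), NaOCl (1.1 equiv), NaHCO3, CH2Cl2/H2O, 0 °C
Reagents that add atoms: none
Why: The Anelli oxidation (oxoammonium-mediated) stops at the aldehyde for an unhindered primary alcohol in the two-phase system and leaves the methyl ester untouched.

**Step 3**
Reactants: 3 methyl 16-oxohexadecanoate; 4 dimethyl succinate
Product: 6 (3E)-19-methoxy-3-(methoxycarbonyl)-19-oxononadec-3-enoic acid, via racemic Stobbe lactone 5 (not isolated)
Conditions: KOtBu (1.2 equiv), tBuOH, 40 °C, slow addition of 3 + 4; then aq. HCl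
Reagents that add atoms: none
Why: In the Stobbe condensation, aldol addition of the succinate enolate, lactonisation to paraconic ester 5 and irreversible E1cB ring opening give the half-ester with the free acid on the CH2 arm; any Z isomer is carried on because both alkene isomers converge in step 4.

**Step 4**
Reactants: 6 (3E)-19-methoxy-3-(methoxycarbonyl)-19-oxononadec-3-enoic acid
Product: 7 (3R)-19-methoxy-3-(methoxycarbonyl)-19-oxononadecanoic acid
Conditions: [Rh(cod)((S,S)-Et-DuPhos)]BF4 (0.5 mol%), NaOMe (0.1 equiv), H2 (6 bar), MeOH, 25 °C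
Reagents that add atoms: none
Why: In this rhodium-catalysed asymmetric hydrogenation of an itaconate-type Stobbe half-ester, two-point binding of the alkene and the carboxylate arm to the cationic bisphospholane complex fixes the face of H2 delivery and sets C3 as R (expected ≥97% ee by analogy with alkyl Stobbe half-esters; the same spatial arrangement is labelled 3S in lactone 8 only because the CIP priorities change).

**Step 5**
Reactants: 7 (3R)-19-methoxy-3-(methoxycarbonyl)-19-oxononadecanoic acid
Product: 8 methyl (2R,3S)-2-(15-methoxy-15-oxopentadecyl)-5-oxooxolane-3-carboxylate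
Conditions: [Mn(OTf)2((S,S)-TIPSpdp)] (2 mol%), H2O2 (1.5 equiv, syringe pump), CF3CH2OH, −20 °C
Reagents that add atoms: none
Why: Proposed new method: the free carboxylate of 7 binds the chiral complex (TIPSpdp = N,N'-bis[(5-triisopropylsilylpyridin-2-yl)methyl]-2,2'-bipyrrolidine) and assists heterolysis of the bound peroxide to a high-valent manganese oxo carboxylate; this abstracts one of the two diastereotopic hydrogens of the only γ-methylene (C4 of 7) by 1,7-hydrogen-atom transfer through a chair-like transition state with the C3 ester and the chain pseudo-equatorial, and fast carboxylate rebound with retention closes the O1–C2 bond, so the 2R centre is set by the ligand-controlled choice of hydrogen, reinforced by the existing centre (trans lactone; both lactone oxygens come from the acid); the two esters do not direct and the remote chain methylenes cannot reach the bound oxidant; the closest known reaction type is the manganese-catalysed, carboxylic-acid-directed enantioselective γ-C–H lactonisation of simple alkanoic acids with H2O2, which has not been shown on succinic half-esters whose γ-C–H is deactivated by a β-ester, nor for catalyst-controlled diastereoselection next to a stereocentre.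

**Step 6**
Reactants: 8 methyl (2R,3S)-2-(15-methoxy-15-oxopentadecyl)-5-oxooxolane-3-carboxylate
Product: 9 (2R,3S)-2-(14-carboxytetradecyl)-5-oxooxolane-3-carboxylic acid
Conditions: 6 M HCl, 1,4-dioxane, reflux
Reagents that add atoms: water, O
Why: Acid-catalysed ester hydrolysis (AAC2) cleaves both methyl esters while the γ-lactone survives because it recloses under acid; base is avoided because it would trigger retro-Stobbe (E1cB) ring opening at C3, and both stereocentres are retained.

**Step 7**
Reactants: 9 (2R,3S)-2-(14-carboxytetradecyl)-5-oxooxolane-3-carboxylic acid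
Product: 11 (2R,3S)-2-(14-carboxytetradecyl)-4-methylidene-5-oxooxolane-3-carboxylic acid, via α-carboxy lactone 10 (not isolated)
Conditions: MeOMgOCO2Me (2 M in DMF), 135 °C; aq. HCl; then 37% aq. HCHO, PhNHMe, NaOAc, AcOH, 25 °C
Reagents that add atoms: formaldehyde, C=O
Why: Stiles carboxylation of the lactone α-carbon as a magnesium chelate followed by decarboxylative Mannich methylenation (the CO2 unit lent by MeOMgOCO2Me leaves again) is the established endgame for paraconic acids; it touches neither stereocentre, and the ω-acid is only carried as its magnesium salt.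

**Compound list**
1 | hexadecanolide (oxacycloheptadecan-2-one) | O=C1CCCCCCCCCCCCCCCO1 | starting material
2 | methyl 16-hydroxyhexadecanoate | COC(=O)CCCCCCCCCCCCCCCO | intermediate
3 | methyl 16-oxohexadecanoate | COC(=O)CCCCCCCCCCCCCCC=O | intermediate
4 | dimethyl succinate (dimethyl butanedioate) | COC(=O)CCC(=O)OC | starting material
5 | racemic Stobbe lactone: methyl 2-(15-methoxy-15-oxopentadecyl)-5-oxooxolane-3-carboxylate, cis/trans mixture, not isolated | COC(=O)CCCCCCCCCCCCCCC1OC(=O)CC1C(=O)OC | intermediate
6 | (3E)-19-methoxy-3-(methoxycarbonyl)-19-oxononadec-3-enoic acid | OC(=O)C/C(C(=O)OC)=C\CCCCCCCCCCCCCCC(=O)OC | intermediate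
7 | (3R)-19-methoxy-3-(methoxycarbonyl)-19-oxononadecanoic acid | OC(=O)C[C@@H](CCCCCCCCCCCCCCCC(=O)OC)C(=O)OC | intermediate
8 | methyl (2R,3S)-2-(15-methoxy-15-oxopentadecyl)-5-oxooxolane-3-carboxylate (trans) | C1C(=O)O[C@H](CCCCCCCCCCCCCCC(=O)OC)[C@H]1C(=O)OC | intermediate
9 | (2R,3S)-2-(14-carboxytetradecyl)-5-oxooxolane-3-carboxylic acid (trans) | C1C(=O)O[C@H](CCCCCCCCCCCCCCC(=O)O)[C@H]1C(=O)O | intermediate
10 | (2R,3S)-2-(14-carboxytetradecyl)-5-oxooxolane-3,4-dicarboxylic acid, C4 epimers, not isolated | OC(=O)C1C(=O)O[C@H](CCCCCCCCCCCCCCC(=O)O)[C@H]1C(=O)O | intermediate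
11 | (2R,3S)-2-(14-carboxytetradecyl)-4-methylidene-5-oxooxolane-3-carboxylic acid (CNP0222442.1) | C=C1C(=O)O[C@H](CCCCCCCCCCCCCCC(=O)O)[C@H]1C(=O)O | target

**Totals**
Total step count: 7. Longest linear sequence: 7 steps (1 → 11).

**Three steps most likely to fail**

Step 5 (proposed C–H lactonisation).
- Risks: low conversion because the γ-C–H is β to an ester; desaturation back to 6; wrong diastereomer; oxidation of remote chain methylenes.
- Within the route, the (S,S) and (R,R) forms of the manganese complex are compared in the first run to find the matched one. Because 7 is already enantioenriched, the cis lactone is a diastereomer and is removed by chromatography, so the step costs yield, not ee.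
- Fallback with known chemistry, setting out from aldehyde 3: photocatalytic hydroacylation of dimethyl maleate with 3 ((nBu4N)4[W10O32] 2 mol%, 365 nm, MeCN) gives the keto triester dimethyl 2-(16-methoxy-16-oxohexadecanoyl)butanedioate F3. Asymmetric transfer hydrogenation with dynamic kinetic resolution (RuCl(p-cymene)[(R,R)-TsDPEN] or its antipode, whichever gives the 1R carbinol, HCO2H/Et3N) gives the hydroxy triester dimethyl 2-[(1R)-1-hydroxy-16-methoxy-16-oxohexadecyl]butanedioate F4. F4 lactonises onto the CH2CO2Me arm (cat. TsOH, toluene) and is equilibrated at C3 with DBU to the trans lactone, which rejoins the route at 8; steps 3 and 4 are then not needed.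

Step 3 (Stobbe condensation).
- Risks: self-aldol of the enolisable long-chain aldehyde; base-induced deconjugation to the β,γ-unsaturated isomer, which would carry a racemic C3 into step 4 and erode ee; partial tert-butyl transesterification.
- Fallback, setting out from 3: trimethyl phosphonoacetate is alkylated with tert-butyl bromoacetate (NaH, THF) to the phosphonosuccinate 4-tert-butyl 1-methyl 2-(dimethoxyphosphoryl)butanedioate F1. Horner–Wadsworth–Emmons olefination of 3 with F1 (NaH, THF, 0 °C) gives the mixed diester 4-tert-butyl 1-methyl (2E)-2-(16-methoxy-16-oxohexadecylidene)butanedioate F2, with no alkoxide and no lactone intermediate. CF3CO2H in CH2Cl2 then removes the tert-butyl group and the route is rejoined at 6.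

Step 7 (α-methylenation).
- Risks: poor conversion of the diacid as its magnesium salts; migration of the exocyclic alkene into the ring; epimerisation at C3 at 135 °C.
- Fallback, setting out from 9: trianion formation (LiN(SiMe3)2 3.3 equiv, THF/DMPU, −78 °C) and aminomethylation with Me2N=CH2+ I− gives the Mannich base (2R,3S)-2-(14-carboxytetradecyl)-4-[(dimethylamino)methyl]-5-oxooxolane-3-carboxylic acid F5. N-Methylation (MeI, MeOH) gives the quaternary salt (2R,3S)-2-(14-carboxytetradecyl)-5-oxo-4-[(trimethylammonio)methyl]oxolane-3-carboxylic acid iodide F6. Aqueous NaHCO3 at 25 °C eliminates trimethylamine and the route is rejoined at 11.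

**Further compounds**
F1 | step 3 | 4-tert-butyl 1-methyl 2-(dimethoxyphosphoryl)butanedioate | COC(=O)C(CC(=O)OC(C)(C)C)P(=O)(OC)OC
F2 | step 3 | 4-tert-butyl 1-methyl (2E)-2-(16-methoxy-16-oxohexadecylidene)butanedioate | CC(C)(C)OC(=O)C/C(C(=O)OC)=C\CCCCCCCCCCCCCCC(=O)OC
F3 | step 5 | dimethyl 2-(16-methoxy-16-oxohexadecanoyl)butanedioate | COC(=O)CC(C(=O)OC)C(=O)CCCCCCCCCCCCCCC(=O)OC
F4 | step 5 | dimethyl 2-[(1R)-1-hydroxy-16-methoxy-16-oxohexadecyl]butanedioate (C2 epimers) | COC(=O)CC(C(=O)OC)[C@H](O)CCCCCCCCCCCCCCC(=O)OC
F5 | step 7 | (2R,3S)-2-(14-carboxytetradecyl)-4-[(dimethylamino)methyl]-5-oxooxolane-3-carboxylic acid (C4 epimers) | CN(C)CC1C(=O)O[C@H](CCCCCCCCCCCCCCC(=O)O)[C@H]1C(=O)O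
F6 | step 7 | (2R,3S)-2-(14-carboxytetradecyl)-5-oxo-4-[(trimethylammonio)methyl]oxolane-3-carboxylic acid iodide (C4 epimers) | C[N+](C)(C)CC1C(=O)O[C@H](CCCCCCCCCCCCCCC(=O)O)[C@H]1C(=O)O.[I-]
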